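**Plan**
- Feature: in ring C the neighbours C3 and C4 carry only the gallate oxygen (C3) and only ring A (C4, a CH2). The pair is the reduced form of a C3=C4 enol ester, an alkene that divides into a ring A styrene carbon and an open-chain 1-acyloxyvinyl carbon.
- Cuts, in retrosynthetic order: the six benzyl ethers and the C–H bonds at C3 and C4; C3=C4 (ring-closing metathesis); the ester O–C3 bond (acid added across an alkyne); O1–C2 (propargylic etherification); C2–C3 (ethynyl Grignard) and the ring A vinyl C=C (Wittig).
- Forward: the ring A vinylphenol and the ring B propargylic acetate are joined at O1–C2, the gallate is added across the alkyne, ring C closes last by metathesis, and one hydrogenation finishes.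
- Stereochemistry: C2 is set by a chiral copper–pybox catalyst from the racemic acetate (stereoconvergent). C3 follows from C2, hydrogen being delivered to the chromene face anti to the 2-aryl group, which gives the 2,3-cis (2R,3R) ester.

Key step: step 6

Assumption: the (R,R)-diphenyl-pybox ligand is taken to give the (S)-configured propargylic ether of step 4; should a first run show the opposite sense, the (S,S)-ligand is used instead.
Remark: 3,4,5-tris(benzyloxy)benzoic acid is an article of commerce and is used as bought.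

**Step 1**
Reactants: 1 2,4,6-trihydroxybenzaldehyde
Product: 2 2,4-bis(benzyloxy)-6-hydroxybenzaldehyde
Conditions: BnBr (2.1 equiv), K2CO3 (2.2 equiv), DMF, 0 °C to rt
Reagents that add atoms: benzyl bromide, BrCc1ccccc1
Why: Williamson etherification should stop at the dibenzyl ether because the remaining ortho hydroxyl is deactivated by its hydrogen bond to the formyl group.

**Step 2**
Reactants: 2 2,4-bis(benzyloxy)-6-hydroxybenzaldehyde
Product: 3 3,5-bis(benzyloxy)-2-vinylphenol
Conditions: Ph3PCH3Br (3 equiv), KOtBu (3 equiv), THF, 0 °C to rt; product kept cold with a trace of BHT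
Reagents that add atoms: methyltriphenylphosphonium bromide, C[P+](c1ccccc1)(c1ccccc1)c1ccccc1.[Br-]
Why: Wittig methylenation, in which excess ylide first deprotonates the phenol and the phenoxide aldehyde is still converted on warming, as with other salicylaldehydes.

**Step 3**
Reactants: 4 4-(benzyloxy)benzaldehyde; 5 ethynylmagnesium bromide
Product: 7 rac-1-[4-(benzyloxy)phenyl]prop-2-yn-1-yl acetate, via bromomagnesium propargylic alkoxide 6 (not isolated)
Conditions: 5 (1.2 equiv), THF, 0 °C; then Ac2O (1.5 equiv), 0 °C to rt; used after quick filtration through Et3N-deactivated silica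
Reagents that add atoms: acetic anhydride, CC(=O)OC(C)=O
Why: Grignard 1,2-addition to the aldehyde followed by acetylation of the magnesium alkoxide in the same flask; the racemate suffices because step 4 is stereoconvergent.

**Step 4**
Reactants: 3 3,5-bis(benzyloxy)-2-vinylphenol; 7 rac-1-[4-(benzyloxy)phenyl]prop-2-yn-1-yl acetate
Product: 8 (S)-1,5-bis(benzyloxy)-3-({1-[4-(benzyloxy)phenyl]prop-2-yn-1-yl}oxy)-2-vinylbenzene
Conditions: CuOTf·1/2C6H6 (5 mol %), (R,R)-Ph-pybox (10 mol %), iPr2NEt (1.5 equiv), THF, −20 °C, under argon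
Reagents that add atoms: none
Why: Copper-catalysed enantioselective propargylic etherification of a phenol, in which the copper acetylide of either enantiomer of 7 loses acetate to the same planar copper allenylidene and the phenoxide adds to its γ-carbon on the face left open by the pybox ligand, setting the future C2 (S by the priority rules, the same spatial arrangement as 2R in the target).

**Step 5**
Reactants: 8 (S)-1,5-bis(benzyloxy)-3-({1-[4-(benzyloxy)phenyl]prop-2-yn-1-yl}oxy)-2-vinylbenzene; 9 3,4,5-tris(benzyloxy)benzoic acid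
Product: 10 (R)-3-[3,5-bis(benzyloxy)-2-vinylphenoxy]-3-[4-(benzyloxy)phenyl]prop-1-en-2-yl 3,4,5-tris(benzyloxy)benzoate
Conditions: 9 (1.3 equiv), [RuCl2(p-cymene)]2 (2 mol %), P(2-furyl)3 (8 mol %), Na2CO3 (4 mol %), toluene, 50 °C
Reagents that add atoms: none
Why: Ruthenium-catalysed Markovnikov hydro-acyloxylation of a terminal alkyne, in which the carboxylate adds to the internal carbon of the ruthenium-bound alkyne, so the gallate arrives without any hydroxyl being acylated and the stereocentre is untouched (the descriptor becomes R only because the new enol ester carbon outranks the aryl group).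

**Step 6**
Reactants: 10 (R)-3-[3,5-bis(benzyloxy)-2-vinylphenoxy]-3-[4-(benzyloxy)phenyl]prop-1-en-2-yl 3,4,5-tris(benzyloxy)benzoate
Product: 11 (R)-5,7-bis(benzyloxy)-2-[4-(benzyloxy)phenyl]-2H-chromen-3-yl 3,4,5-tris(benzyloxy)benzoate
Conditions: second-generation Hoveyda–Grubbs catalyst [RuCl2(H2IMes)(=CH-C6H4-2-OiPr)] (2 × 5 mol %), 1,4-benzoquinone (10 mol %), toluene (5 mM), 80 °C, argon sparge, dark
Reagents that add atoms: none
Why: Proposed new method: the ruthenium alkylidene should load on the monosubstituted ring A styrene, add across the 1,1-disubstituted enol ester of the same molecule to a ruthenacyclobutane that holds C4 and C3, and cyclorevert to the C3=C4 alkene and Ru=CH2, so that ethylene is the only by-product and no acyloxy-substituted carbene has to form. The closest known reactions are the ring-closing metathesis of 2-vinylphenyl allyl ethers to 2H-chromenes and that of 1,1-disubstituted enol ethers, silyl enol ethers and enol phosphates; an enol carboxylate as the partner is the unproven element, and its lower electron density is offset by the short, rigid tether through O1 and C2. Ring C (O1, C2, C3, C4, C4a, C8a) closes as a six-membered ring from a 1,7-diene, both reacting alkene carbons becoming ring members. No stereocentre is formed; C2 from step 4 is a spectator and should be kept because the medium is neutral and aprotic (no ionisation of the benzylic, allylic aryl ether), the temperature stays below that of an aryl allyl ether Claisen rearrangement, and light is excluded (no electrocyclic opening of the chromene). The selectivity needed is ring closure over oligomerisation and over alkene migration, secured by there being only two alkenes in the molecule, by high dilution with ethylene removal, and by benzoquinone as a trap for ruthenium hydrides.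

**Step 7**
Reactants: 11 (R)-5,7-bis(benzyloxy)-2-[4-(benzyloxy)phenyl]-2H-chromen-3-yl 3,4,5-tris(benzyloxy)benzoate
Product: 13 (2R,3R)-5,7-dihydroxy-2-(4-hydroxyphenyl)chroman-3-yl 3,4,5-trihydroxybenzoate, via hexa-O-benzyl cis-ester 12 (not isolated)
Conditions: H2 (1 atm), 10% Pd/C, THF–EtOAc 1:1, rt, dark; filtered and concentrated under argon
Reagents that add atoms: none
Why: Heterogeneous catalytic hydrogenation should add H2 syn to the C3=C4 enol ester from the face anti to the pseudoaxial 2-aryl group, which sets C3 as R and the 2,3-cis relationship (the sense known from hydrogenation of flavylium salts to cis-flavan-3-ols), and continued hydrogenolysis then cleaves the six aryl benzyl ethers, which react faster than the cyclic C2–O1 ether.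

**Compound list**
1 | 2,4,6-trihydroxybenzaldehyde | O=Cc1c(O)cc(O)cc1O | starting material
2 | 2,4-bis(benzyloxy)-6-hydroxybenzaldehyde | O=Cc1c(O)cc(OCc2ccccc2)cc1OCc1ccccc1 | intermediate
3 | 3,5-bis(benzyloxy)-2-vinylphenol | C=Cc1c(O)cc(OCc2ccccc2)cc1OCc1ccccc1 | intermediate
4 | 4-(benzyloxy)benzaldehyde | O=Cc1ccc(OCc2ccccc2)cc1 | starting material
5 | ethynylmagnesium bromide | C#C[Mg]Br | starting material
6 | bromomagnesium 1-[4-(benzyloxy)phenyl]prop-2-yn-1-olate (racemic, not isolated) | C#CC(O[Mg]Br)c1ccc(OCc2ccccc2)cc1 | intermediate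
7 | rac-1-[4-(benzyloxy)phenyl]prop-2-yn-1-yl acetate | C#CC(OC(C)=O)c1ccc(OCc2ccccc2)cc1 | intermediate
8 | (S)-1,5-bis(benzyloxy)-3-({1-[4-(benzyloxy)phenyl]prop-2-yn-1-yl}oxy)-2-vinylbenzene | C=Cc1c(OCc2ccccc2)cc(OCc2ccccc2)cc1O[C@@H](C#C)c1ccc(OCc2ccccc2)cc1 | intermediate
9 | 3,4,5-tris(benzyloxy)benzoic acid | OC(=O)c1cc(OCc2ccccc2)c(OCc2ccccc2)c(OCc2ccccc2)c1 | starting material
10 | (R)-3-[3,5-bis(benzyloxy)-2-vinylphenoxy]-3-[4-(benzyloxy)phenyl]prop-1-en-2-yl 3,4,5-tris(benzyloxy)benzoate | C=Cc1c(OCc2ccccc2)cc(OCc2ccccc2)cc1O[C@@H](C(=C)OC(=O)c1cc(OCc2ccccc2)c(OCc2ccccc2)c(OCc2ccccc2)c1)c1ccc(OCc2ccccc2)cc1 | intermediate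
11 | (R)-5,7-bis(benzyloxy)-2-[4-(benzyloxy)phenyl]-2H-chromen-3-yl 3,4,5-tris(benzyloxy)benzoate | O=C(OC1=Cc2c(OCc3ccccc3)cc(OCc3ccccc3)cc2O[C@@H]1c1ccc(OCc2ccccc2)cc1)c1cc(OCc2ccccc2)c(OCc2ccccc2)c(OCc2ccccc2)c1 | intermediate
12 | (2R,3R)-5,7-bis(benzyloxy)-2-[4-(benzyloxy)phenyl]chroman-3-yl 3,4,5-tris(benzyloxy)benzoate (hexa-O-benzyl cis-ester, not isolated) | O=C(O[C@@H]1Cc2c(OCc3ccccc3)cc(OCc3ccccc3)cc2O[C@@H]1c1ccc(OCc2ccccc2)cc1)c1cc(OCc2ccccc2)c(OCc2ccccc2)c(OCc2ccccc2)c1 | intermediate
13 | (2R,3R)-5,7-dihydroxy-2-(4-hydroxyphenyl)chroman-3-yl 3,4,5-trihydroxybenzoate | O=C(O[C@@H]1Cc2c(O)cc(O)cc2O[C@@H]1c1ccc(O)cc1)c1cc(O)c(O)c(O)c1 | target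

**Step count and risks**
Total step count: 7. Longest linear sequence: 6 steps (steps 1, 2, 4, 5, 6 and 7, from compound 1).

Step 6 (ring-closing metathesis on the enol gallate). The ruthenium carbene formed on the styrene may rest as an ortho-alkoxy chelate and fail to engage the hindered, electron-poor enol ester, so that the catalyst decays or ruthenium hydrides start to move double bonds. The fallback uses known chemistry, sets out from 8 and comes back to the route at 12. Semi-hydrogenation of the alkyne of 8 (H2, Pd/CaCO3 poisoned with Pb(OAc)2, quinoline, EtOAc) should give the allyl ether (S)-1,5-bis(benzyloxy)-3-({1-[4-(benzyloxy)phenyl]prop-2-en-1-yl}oxy)-2-vinylbenzene F1. Ring-closing metathesis of this 2-vinylphenyl allyl ether with the second-generation Grubbs catalyst [RuCl2(H2IMes)(PCy3)(=CHPh)] in CH2Cl2 at 40 °C, a well-known chromene synthesis, should give (S)-5,7-bis(benzyloxy)-2-[4-(benzyloxy)phenyl]-2H-chromene F2. Hydroboration with BH3·THF at 0 °C, anti to the 2-aryl group and with boron at C3, should give the alkylborane, written as [(2S,3S)-5,7-bis(benzyloxy)-2-[4-(benzyloxy)phenyl]chroman-3-yl]borane F3, which is not isolated. Oxidation with NaOH and H2O2 then gives the trans alcohol (2R,3S)-5,7-bis(benzyloxy)-2-[4-(benzyloxy)phenyl]chroman-3-ol F4. Dess–Martin oxidation gives (R)-5,7-bis(benzyloxy)-2-[4-(benzyloxy)phenyl]chroman-3-one F5. Reduction with LiBH(s-Bu)3 in THF at −78 °C, from the face anti to the 2-aryl group, gives the cis alcohol (2R,3R)-5,7-bis(benzyloxy)-2-[4-(benzyloxy)phenyl]chroman-3-ol F6. Esterification of F6 with 9 (DCC, DMAP, CH2Cl2) gives 12, here isolated, which is debenzylated under the conditions of step 7.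

Step 4 (propargylic etherification). Enantioselectivity may be eroded by uncatalysed ionisation of the p-alkoxybenzylic acetate, and the electron-rich ring A may be propargylated at carbon in place of oxygen. The fallback fixes the stereocentre in the alcohol and forms O1–C2 by inversion; it sets out from 4 and 5 and comes back at 8. Grignard addition with aqueous work-up gives rac-1-[4-(benzyloxy)phenyl]prop-2-yn-1-ol F7. Lipase resolution (immobilised Candida antarctica lipase B, vinyl acetate, toluene) is expected by Kazlauskas' rule to acetylate the R enantiomer and give (R)-1-[4-(benzyloxy)phenyl]prop-2-yn-1-yl acetate F8, the S alcohol being left behind. Methanolysis (K2CO3, MeOH, 0 °C) gives (R)-1-[4-(benzyloxy)phenyl]prop-2-yn-1-ol F9. Mitsunobu etherification of F9 with phenol 3 (PPh3, DIAD, toluene, −20 °C) should give 8 with inversion.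

Step 7 (hydrogenation and debenzylation). On the palladium surface the C3=C4 double bond may migrate toward C2 and erase that stereocentre, the allylic and benzylic C2–O1 bond may be hydrogenolysed before the alkene is saturated, and the facial selectivity may be incomplete. The fallback separates alkene reduction from deprotection; it sets out from 11 and comes back at 13 by way of 12, which is isolated. Homogeneous, ester-carbonyl-chelated hydrogenation of the enol ester with a cationic rhodium diphosphine catalyst such as [Rh(cod)(dppb)]BF4 (H2, 10 bar, CH2Cl2) touches neither benzyl ethers nor ring C–O bonds, and a chiral diphosphine of the matched sense could reinforce the substrate bias. The isolated 12 is then debenzylated with H2 over Pd(OH)2/C in THF–MeOH, the standard last step for perbenzylated flavan-3-ol gallates.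

**Further compounds**
F1 | step 6 | (S)-1,5-bis(benzyloxy)-3-({1-[4-(benzyloxy)phenyl]prop-2-en-1-yl}oxy)-2-vinylbenzene | C=Cc1c(OCc2ccccc2)cc(OCc2ccccc2)cc1O[C@@H](C=C)c1ccc(OCc2ccccc2)cc1
F2 | step 6 | (S)-5,7-bis(benzyloxy)-2-[4-(benzyloxy)phenyl]-2H-chromene | C1=Cc2c(OCc3ccccc3)cc(OCc3ccccc3)cc2O[C@@H]1c1ccc(OCc2ccccc2)cc1
F3 | step 6 | [(2S,3S)-5,7-bis(benzyloxy)-2-[4-(benzyloxy)phenyl]chroman-3-yl]borane (not isolated) | B[C@H]1Cc2c(OCc3ccccc3)cc(OCc3ccccc3)cc2O[C@@H]1c1ccc(OCc2ccccc2)cc1
F4 | step 6 | (2R,3S)-5,7-bis(benzyloxy)-2-[4-(benzyloxy)phenyl]chroman-3-ol | O[C@H]1Cc2c(OCc3ccccc3)cc(OCc3ccccc3)cc2O[C@@H]1c1ccc(OCc2ccccc2)cc1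
F5 | step 6 | (R)-5,7-bis(benzyloxy)-2-[4-(benzyloxy)phenyl]chroman-3-one | O=C1Cc2c(OCc3ccccc3)cc(OCc3ccccc3)cc2O[C@@H]1c1ccc(OCc2ccccc2)cc1
F6 | step 6 | (2R,3R)-5,7-bis(benzyloxy)-2-[4-(benzyloxy)phenyl]chroman-3-ol | O[C@@H]1Cc2c(OCc3ccccc3)cc(OCc3ccccc3)cc2O[C@@H]1c1ccc(OCc2ccccc2)cc1
F7 | step 4 | rac-1-[4-(benzyloxy)phenyl]prop-2-yn-1-ol | C#CC(O)c1ccc(OCc2ccccc2)cc1
F8 | step 4 | (R)-1-[4-(benzyloxy)phenyl]prop-2-yn-1-yl acetate | CC(=O)O[C@H](C#C)c1ccc(OCc2ccccc2)cc1
F9 | step 4 | (R)-1-[4-(benzyloxy)phenyl]prop-2-yn-1-ol | O[C@H](C#C)c1ccc(OCc2ccccc2)cc1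
F0 | step 7 | none | none
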